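**Plan**

Numbering runs from the acetoxymethylene carbon (C1) to the isopropylidene carbon (C15); C3′ is the hydroxymethyl carbon on C3.
Cuts, in retrosynthetic order: the two silyl ethers and the acetate; C3–C4 (sp2–sp3 coupling); C4=C5 of a vinyl oxirane (Wittig); C14=C15 (cross-metathesis); the C6–O bond of the oxirane (epoxide migration); C12–C13 (allylboration). This leaves (R)-linalool (C5–C12 with both methyls) and a butynediol-derived C1–C3/C3′ iodide.
Forward: linalool is oxidised at its E-methyl to the C12 enal, allylated, silylated and epoxidised at the vinyl group (C5–C6). The only ring of the target, the C6–C7 oxirane, then closes when the C7 alkoxide displaces the old epoxide oxygen at C6. The prenyl end, C4 and last C1–C3 are then added.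
Feature used: C7 is a methyl- and oxygen-bearing quaternary carbon with C6 and C5 beside it. This is the carbinol carbon and vinyl group of linalool, so the C7–O bond of the oxirane is never made or broken.
Stereochemistry: C7 comes from (R)-linalool. C6 comes from a ligand-controlled epoxidation followed by inversion in the ring closure. C12 comes from a reagent-controlled allylboration. C2=C3 comes from a hydroxyl-directed trans-hydroalumination/iodination and a stereoretentive coupling. C10=C11 comes from the E-selective SeO2 oxidation.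

Key step: step 6

Assumption: commercial (R)-(−)-linalool is taken at high enantiomeric purity, so that C7 needs no further control.

**Route**

Step 1
Reactants: 1 (R)-linalool
Product: 2 (2E,6R)-2,6-dimethylocta-2,7-diene-1,6-diol (C12 allylic alcohol)
Conditions: SeO2 (0.3 equiv), t-BuOOH, CH2Cl2, 0 °C to rt
Reagents that add atoms: tert-butyl hydroperoxide, CC(C)(C)OO (terminal source of the oxygen); selenium dioxide, O=[Se]=O (carrier that places it on C12)
Why: Riley-type allylic oxidation (ene reaction, then [2,3]-sigmatropic shift) should oxidise the methyl trans to the chain on the trisubstituted alkene to the E-allylic alcohol, since the vinyl group has no allylic hydrogen and the tertiary alcohol cannot be oxidised.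

Step 2
Reactants: 2 (2E,6R)-2,6-dimethylocta-2,7-diene-1,6-diol
Product: 3 (2E,6R)-6-hydroxy-2,6-dimethylocta-2,7-dienal (C12 enal)
Conditions: MnO2, CH2Cl2, rt
Reagents that add atoms: none
Why: MnO2 oxidation of an allylic alcohol should touch only the primary allylic hydroxyl and keep the E geometry of C10=C11.

Step 3
Reactants: 3 (2E,6R)-6-hydroxy-2,6-dimethylocta-2,7-dienal
Product: 5 (4R,5E,9R)-5,9-dimethylundeca-1,5,10-triene-4,9-diol (12R homoallylic alcohol), via diisopinocampheylborinate ester 4 (not isolated)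
Conditions: B-allyldiisopinocampheylborane from (−)-α-pinene, Et2O, −78 °C; then NaOH, H2O2, 0 °C to rt
Reagents that add atoms: B-allyldiisopinocampheylborane from (−)-α-pinene, C=CCB([C@@H]1[C@@H](C)[C@@H]2C[C@H](C1)C2(C)C)[C@@H]1[C@@H](C)[C@@H]2C[C@H](C1)C2(C)C
Why: Brown allylboration through a closed six-membered chair transition state should add the allyl group 1,2 to the Re face of the enal carbonyl under control of the isopinocampheyl groups, setting (12R) by reagent control.

Step 4
Reactants: 5 (4R,5E,9R)-5,9-dimethylundeca-1,5,10-triene-4,9-diol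
Product: 6 (3R,6E,8R)-8-[(tert-butyldimethylsilyl)oxy]-3,7-dimethylundeca-1,6,10-trien-3-ol (C12 TBS ether, C7 hydroxyl free)
Conditions: TBSCl, imidazole, DMF, 0 °C to rt
Reagents that add atoms: tert-butyldimethylsilyl chloride, CC(C)(C)[Si](C)(C)Cl
Why: Silyl ether formation should take place only at the secondary allylic hydroxyl, which removes the one hydroxyl that could direct an oxidant to C10=C11 and leaves the hindered C7 hydroxyl free as the directing group for step 5.

Step 5
Reactants: 6 (3R,6E,8R)-8-[(tert-butyldimethylsilyl)oxy]-3,7-dimethylundeca-1,6,10-trien-3-ol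
Product: 7 (2R,5E,7R)-7-[(tert-butyldimethylsilyl)oxy]-6-methyl-2-[(2S)-oxiran-2-yl]deca-5,9-dien-2-ol ((6S,7R)-5,6-epoxy-7-ol)
Conditions: Hf(OtBu)4 (cat.), chiral bishydroxamic acid ligand on a trans-1,2-diaminocyclohexane backbone (cat., the antipode that delivers oxygen to the Si face of C6), cumene hydroperoxide, 4 Å MS, toluene, 0 °C to rt
Reagents that add atoms: cumene hydroperoxide, CC(C)(OO)c1ccccc1
Why: Hydroxyl-directed, ligand-controlled epoxidation of a tertiary allylic alcohol (metal–bishydroxamic acid catalysis) should deliver the peroxide oxygen from the metal-bound C7 alkoxide to the adjacent vinyl group on the Si face of C6, setting (6S), while C10=C11 is only bishomoallylic and shielded by the silyloxy-bearing C12 and the terminal allyl alkene has no directing group.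

Step 6
Reactants: 7 (2R,5E,7R)-7-[(tert-butyldimethylsilyl)oxy]-6-methyl-2-[(2S)-oxiran-2-yl]deca-5,9-dien-2-ol
Product: 8 [(2R,3R)-3-[(3E,5R)-5-[(tert-butyldimethylsilyl)oxy]-4-methylocta-3,7-dien-1-yl]-3-methyloxiran-2-yl]methanol ((6R,7R)-6,7-epoxy-5-ol)
Conditions: NaH (1.1 equiv), THF, 0 °C to rt; then aq NH4Cl
Reagents that add atoms: none
Why: NaH turns the C7 hydroxyl of 7 into the tertiary alkoxide, which attacks C6 of the neighbouring C5–C6 oxirane from the side opposite the departing oxygen, so that the new C6–O bond forms as the old one breaks and the oxygen stays on C5 as a primary alkoxide. The closest known reaction is the Payne rearrangement of 1,2-epoxy-3-ols to 2,3-epoxy-1-ols. The one ring closed, the C6–C7 oxirane, forms by a 3-exo-tet closure. The only stereochemical event is inversion at C6, fixed by the SN2 geometry, so that (6S) in 7 becomes (6R) in 8, while C7 keeps the configuration of linalool because its C–O bond is untouched. The step needs the equilibrium to lie on the side of 8, which the trisubstituted oxirane and the less basic primary alkoxide should secure in an aprotic medium, and it needs C5 to be free from attack by an outside nucleophile, which NaH in THF ensures.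

Step 7
Reactants: 8 [(2R,3R)-3-[(3E,5R)-5-[(tert-butyldimethylsilyl)oxy]-4-methylocta-3,7-dien-1-yl]-3-methyloxiran-2-yl]methanol
Product: 9 [(2R,3R)-3-[(3E,5R)-5-[(tert-butyldimethylsilyl)oxy]-4,8-dimethylnona-3,7-dien-1-yl]-3-methyloxiran-2-yl]methanol (prenyl terminus complete)
Conditions: 2-methyl-2-butene (excess), second-generation Grubbs catalyst RuCl2(=CHPh)(PCy3)(H2IMes) (cat.), CH2Cl2, rt
Reagents that add atoms: 2-methyl-2-butene, CC=C(C)C
Why: Olefin cross-metathesis should exchange the methylene of the monosubstituted allyl terminus for the isopropylidene of 2-methyl-2-butene, the trisubstituted C10=C11 alkene, the oxirane and the primary alcohol being inert to the ruthenium carbene and the linalool vinyl group, which would otherwise ring-close onto C10, being already gone.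

Step 8
Reactants: 9 [(2R,3R)-3-[(3E,5R)-5-[(tert-butyldimethylsilyl)oxy]-4,8-dimethylnona-3,7-dien-1-yl]-3-methyloxiran-2-yl]methanol
Product: 10 (2S,3R)-3-[(3E,5R)-5-[(tert-butyldimethylsilyl)oxy]-4,8-dimethylnona-3,7-dien-1-yl]-3-methyloxirane-2-carbaldehyde (C5 aldehyde)
Conditions: TEMPO (cat.), PhI(OAc)2, CH2Cl2, rt
Reagents that add atoms: none
Why: Oxoammonium-mediated (TEMPO/PhI(OAc)2) oxidation of a primary alcohol should stop at the aldehyde under near-neutral conditions that spare the oxirane, silyl ether and alkenes, and C6 cannot epimerise because it is an oxirane carbon.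

Step 9
Reactants: 10 (2S,3R)-3-[(3E,5R)-5-[(tert-butyldimethylsilyl)oxy]-4,8-dimethylnona-3,7-dien-1-yl]-3-methyloxirane-2-carbaldehyde
Product: 11 (2R,3R)-3-[(3E,5R)-5-[(tert-butyldimethylsilyl)oxy]-4,8-dimethylnona-3,7-dien-1-yl]-2-ethenyl-3-methyloxirane (vinyl oxirane, C4=C5)
Conditions: Ph3PCH3Br, NaN(SiMe3)2, THF, 0 °C; then 10, −78 °C to 0 °C
Reagents that add atoms: methyltriphenylphosphonium bromide, C[P+](c1ccccc1)(c1ccccc1)c1ccccc1.[Br-]
Why: Wittig methylenation should convert the epoxy aldehyde into the vinyl oxirane at low temperature, bringing in C4 without touching the oxirane.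

Step 10
Reactants: 12 but-2-yne-1,4-diol
Product: 13 4-[(tert-butyldimethylsilyl)oxy]but-2-yn-1-ol
Conditions: TBSCl (1 equiv), imidazole, THF, 0 °C, diol in threefold excess
Reagents that add atoms: tert-butyldimethylsilyl chloride, CC(C)(C)[Si](C)(C)Cl
Why: Statistical monosilylation of a symmetrical diol used in excess should give mainly the mono-ether, the water-soluble surplus diol being washed out.

Step 11
Reactants: 13 4-[(tert-butyldimethylsilyl)oxy]but-2-yn-1-ol
Product: 15 (2Z)-4-[(tert-butyldimethylsilyl)oxy]-3-iodobut-2-en-1-ol, via cyclic sodium alkenylalanate 14 (not isolated)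
Conditions: NaAlH2(OCH2CH2OMe)2, THF, 0 °C to rt; then I2, −78 °C to 0 °C
Reagents that add atoms: iodine, [I][I]
Why: Hydroxyl-directed trans-hydroalumination of a propargylic alcohol followed by iodinolysis should deliver hydride to C2 from the aluminium bound to O1, leave aluminium on C3 cis to C1 in a five-membered alanate, and replace it by iodine with retention to give the Z-iodide.

Step 12
Reactants: 11 (2R,3R)-3-[(3E,5R)-5-[(tert-butyldimethylsilyl)oxy]-4,8-dimethylnona-3,7-dien-1-yl]-2-ethenyl-3-methyloxirane; 15 (2Z)-4-[(tert-butyldimethylsilyl)oxy]-3-iodobut-2-en-1-ol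
Product: 17 (2E)-3-({[tert-butyl(dimethyl)silyl]oxy}methyl)-5-[(2R,3R)-3-[(3E,5R)-5-[(tert-butyldimethylsilyl)oxy]-4,8-dimethylnona-3,7-dien-1-yl]-3-methyloxiran-2-yl]pent-2-en-1-ol, via B-alkyl-9-BBN borane 16 (not isolated)
Conditions: 9-BBN, THF, 0 °C to rt until 11 is consumed; then aq K3PO4, 15, Pd(dppf)Cl2 (cat.), AsPh3 (cat.), DMF, rt
Reagents that add atoms: none
Why: 9-BBN hydroboration followed by B-alkyl Suzuki–Miyaura coupling should place boron only on C4 of the monosubstituted vinyl group and then join C4 to C3 on zerovalent palladium with retention at the alkenyl iodide, so that C4 ends cis to C1 across C2=C3.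

Step 13
Reactants: 17 (2E)-3-({[tert-butyl(dimethyl)silyl]oxy}methyl)-5-[(2R,3R)-3-[(3E,5R)-5-[(tert-butyldimethylsilyl)oxy]-4,8-dimethylnona-3,7-dien-1-yl]-3-methyloxiran-2-yl]pent-2-en-1-ol
Product: 18 (2E)-3-({[tert-butyl(dimethyl)silyl]oxy}methyl)-5-[(2R,3R)-3-[(3E,5R)-5-[(tert-butyldimethylsilyl)oxy]-4,8-dimethylnona-3,7-dien-1-yl]-3-methyloxiran-2-yl]pent-2-en-1-yl acetate
Conditions: Ac2O, pyridine, DMAP (cat.), CH2Cl2, 0 °C
Reagents that add atoms: acetic anhydride, CC(=O)OC(C)=O
Why: Acylation with Ac2O/pyridine/DMAP should esterify the only free hydroxyl, the primary allylic C1 alcohol, under conditions to which the oxirane and silyl ethers are stable.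

Step 14
Reactants: 18 (2E)-3-({[tert-butyl(dimethyl)silyl]oxy}methyl)-5-[(2R,3R)-3-[(3E,5R)-5-[(tert-butyldimethylsilyl)oxy]-4,8-dimethylnona-3,7-dien-1-yl]-3-methyloxiran-2-yl]pent-2-en-1-yl acetate
Product: 19 (2E)-3-(hydroxymethyl)-5-[(2R,3R)-3-[(3E,5R)-5-hydroxy-4,8-dimethylnona-3,7-dien-1-yl]-3-methyloxiran-2-yl]pent-2-en-1-yl acetate (target, 6R,7R,12R)
Conditions: Bu4NF, AcOH (1:1), THF, 0 °C to rt
Reagents that add atoms: none
Why: Fluoride-mediated desilylation buffered with acetic acid should cleave both TBS ethers while sparing the allylic acetate and the trisubstituted oxirane, and the acetate cannot migrate because O1 and the C3′ hydroxyl are trans across C2=C3.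

**Compound list**

1 | (R)-linalool, (3R)-3,7-dimethylocta-1,6-dien-3-ol | C=C[C@](C)(O)CCC=C(C)C | starting material
2 | (2E,6R)-2,6-dimethylocta-2,7-diene-1,6-diol | C=C[C@](C)(O)CC/C=C(\C)CO | intermediate
3 | (2E,6R)-6-hydroxy-2,6-dimethylocta-2,7-dienal | C=C[C@](C)(O)CC/C=C(\C)C=O | intermediate
4 | diisopinocampheylborinate ester of 5 at the C12 oxygen (isopinocampheyl groups from (−)-α-pinene) | C=C[C@](C)(O)CC/C=C(\C)[C@H](OB([C@@H]1[C@@H](C)[C@@H]2C[C@H](C1)C2(C)C)[C@@H]1[C@@H](C)[C@@H]2C[C@H](C1)C2(C)C)CC=C | intermediate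
5 | (4R,5E,9R)-5,9-dimethylundeca-1,5,10-triene-4,9-diol | C=C[C@](C)(O)CC/C=C(\C)[C@H](O)CC=C | intermediate
6 | (3R,6E,8R)-8-[(tert-butyldimethylsilyl)oxy]-3,7-dimethylundeca-1,6,10-trien-3-ol | C=C[C@](C)(O)CC/C=C(\C)[C@H](O[Si](C)(C)C(C)(C)C)CC=C | intermediate
7 | (2R,5E,7R)-7-[(tert-butyldimethylsilyl)oxy]-6-methyl-2-[(2S)-oxiran-2-yl]deca-5,9-dien-2-ol | C1O[C@@H]1[C@](C)(O)CC/C=C(\C)[C@H](O[Si](C)(C)C(C)(C)C)CC=C | intermediate
8 | [(2R,3R)-3-[(3E,5R)-5-[(tert-butyldimethylsilyl)oxy]-4-methylocta-3,7-dien-1-yl]-3-methyloxiran-2-yl]methanol | OC[C@H]1O[C@]1(C)CC/C=C(\C)[C@H](O[Si](C)(C)C(C)(C)C)CC=C | intermediate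
9 | [(2R,3R)-3-[(3E,5R)-5-[(tert-butyldimethylsilyl)oxy]-4,8-dimethylnona-3,7-dien-1-yl]-3-methyloxiran-2-yl]methanol | OC[C@H]1O[C@]1(C)CC/C=C(\C)[C@H](O[Si](C)(C)C(C)(C)C)CC=C(C)C | intermediate
10 | (2S,3R)-3-[(3E,5R)-5-[(tert-butyldimethylsilyl)oxy]-4,8-dimethylnona-3,7-dien-1-yl]-3-methyloxirane-2-carbaldehyde | O=C[C@H]1O[C@]1(C)CC/C=C(\C)[C@H](O[Si](C)(C)C(C)(C)C)CC=C(C)C | intermediate
11 | (2R,3R)-3-[(3E,5R)-5-[(tert-butyldimethylsilyl)oxy]-4,8-dimethylnona-3,7-dien-1-yl]-2-ethenyl-3-methyloxirane | C=C[C@H]1O[C@]1(C)CC/C=C(\C)[C@H](O[Si](C)(C)C(C)(C)C)CC=C(C)C | intermediate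
12 | but-2-yne-1,4-diol | OCC#CCO | starting material
13 | 4-[(tert-butyldimethylsilyl)oxy]but-2-yn-1-ol | OCC#CCO[Si](C)(C)C(C)(C)C | intermediate
14 | sodium 2,2-bis(2-methoxyethoxy)-3-{[(tert-butyldimethylsilyl)oxy]methyl}-2,5-dihydro-1,2-oxaluminol-2-uide (cyclic alkenylalanate) | [Na+].COCCO[Al-]1(OCCOC)OCC=C1CO[Si](C)(C)C(C)(C)C | intermediate
15 | (2Z)-4-[(tert-butyldimethylsilyl)oxy]-3-iodobut-2-en-1-ol | OC/C=C(\I)CO[Si](C)(C)C(C)(C)C | intermediate
16 | 9-{2-[(2R,3R)-3-[(3E,5R)-5-[(tert-butyldimethylsilyl)oxy]-4,8-dimethylnona-3,7-dien-1-yl]-3-methyloxiran-2-yl]ethyl}-9-borabicyclo[3.3.1]nonane | C(C[C@H]1O[C@]1(C)CC/C=C(\C)[C@H](O[Si](C)(C)C(C)(C)C)CC=C(C)C)B1C2CCCC1CCC2 | intermediate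
17 | (2E)-3-({[tert-butyl(dimethyl)silyl]oxy}methyl)-5-[(2R,3R)-3-[(3E,5R)-5-[(tert-butyldimethylsilyl)oxy]-4,8-dimethylnona-3,7-dien-1-yl]-3-methyloxiran-2-yl]pent-2-en-1-ol | OC/C=C(/CO[Si](C)(C)C(C)(C)C)CC[C@H]1O[C@]1(C)CC/C=C(\C)[C@H](O[Si](C)(C)C(C)(C)C)CC=C(C)C | intermediate
18 | (2E)-3-({[tert-butyl(dimethyl)silyl]oxy}methyl)-5-[(2R,3R)-3-[(3E,5R)-5-[(tert-butyldimethylsilyl)oxy]-4,8-dimethylnona-3,7-dien-1-yl]-3-methyloxiran-2-yl]pent-2-en-1-yl acetate | CC(=O)OC/C=C(/CO[Si](C)(C)C(C)(C)C)CC[C@H]1O[C@]1(C)CC/C=C(\C)[C@H](O[Si](C)(C)C(C)(C)C)CC=C(C)C | intermediate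
19 | (2E)-3-(hydroxymethyl)-5-[(2R,3R)-3-[(3E,5R)-5-hydroxy-4,8-dimethylnona-3,7-dien-1-yl]-3-methyloxiran-2-yl]pent-2-en-1-yl acetate | CC(=O)OC/C=C(/CO)CC[C@H]1O[C@]1(C)CC/C=C(\C)[C@H](O)CC=C(C)C | target

**Step count and risks**

Total step count: 14. Longest linear sequence: 12 steps (steps 1–9 and 12–14, from 1 to 19).

Steps most likely to fail:

1. Step 5. The catalyst may give poor facial selectivity at C6, or the C7 hydroxyl may direct oxidation to the bishomoallylic C10=C11 alkene instead of the vinyl group. Fallback, leaving from 6: VO(acac)2 (cat.) with t-BuOOH in toluene should epoxidise only the allylic vinyl group, as known for linalool itself, but without control at C6. This would give 7 mixed with its C6 epimer (2R,5E,7R)-7-[(tert-butyldimethylsilyl)oxy]-6-methyl-2-[(2R)-oxiran-2-yl]deca-5,9-dien-2-ol F1. A hydrolytic kinetic resolution of this terminal-epoxide mixture (Jacobsen type) would follow, using 0.55 equiv of water and the antipode of (salen)Co(OAc) (trivalent cobalt; salen = N,N′-bis(3,5-di-tert-butylsalicylidene)-1,2-cyclohexanediamine dianion) that hydrolyses the (R)-configured oxirane. It should turn F1 into the triol (2R,3R,6E,8R)-8-[(tert-butyldimethylsilyl)oxy]-3,7-dimethylundeca-6,10-diene-1,2,3-triol F2 and leave 7, which is separated and re-enters the route at step 6.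

2. Step 12. The alkylborane may be lost during the basic aqueous transmetallation, by 1,3-elimination of the borate onto the neighbouring oxirane or by protodeboronation, before it couples. Fallback, leaving from 16, made as in step 12: immediate oxidation with NaBO3·4H2O should give 2-[(2R,3R)-3-[(3E,5R)-5-[(tert-butyldimethylsilyl)oxy]-4,8-dimethylnona-3,7-dien-1-yl]-3-methyloxiran-2-yl]ethan-1-ol F3. I2, PPh3 and imidazole should convert it into (2R,3R)-3-[(3E,5R)-5-[(tert-butyldimethylsilyl)oxy]-4,8-dimethylnona-3,7-dien-1-yl]-2-(2-iodoethyl)-3-methyloxirane F4. Zinc insertion (Zn dust, LiCl, THF) should give the corresponding alkylzinc iodide F5. A Negishi coupling with 15 (Pd(OAc)2, SPhos, THF, rt, slow addition of the zinc reagent so that the free hydroxyl is tolerated) would return to the route at 17.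

3. Step 1. The SeO2 oxidation may stall, run on to the enal and acid, or the acidic selenium species may rearrange or cyclise the tertiary allylic alcohol. Fallback, leaving from 1: ozonolysis with one equivalent of ozone (CH2Cl2/MeOH, −78 °C, then Me2S) should cleave only the electron-rich trisubstituted alkene and give the hydroxy aldehyde as its lactol (5R)-5-ethenyl-5-methyloxolan-2-ol F6. Wittig olefination with the stabilised ylide Ph3P=C(CH3)CHO in hot toluene should then give the E-enal directly, replacing steps 1 and 2 and rejoining the route at 3.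

Further compounds
F1 | step 5 | (2R,5E,7R)-7-[(tert-butyldimethylsilyl)oxy]-6-methyl-2-[(2R)-oxiran-2-yl]deca-5,9-dien-2-ol | C1O[C@H]1[C@](C)(O)CC/C=C(\C)[C@H](O[Si](C)(C)C(C)(C)C)CC=C
F2 | step 5 | (2R,3R,6E,8R)-8-[(tert-butyldimethylsilyl)oxy]-3,7-dimethylundeca-6,10-diene-1,2,3-triol | OC[C@@H](O)[C@](C)(O)CC/C=C(\C)[C@H](O[Si](C)(C)C(C)(C)C)CC=C
F3 | step 12 | 2-[(2R,3R)-3-[(3E,5R)-5-[(tert-butyldimethylsilyl)oxy]-4,8-dimethylnona-3,7-dien-1-yl]-3-methyloxiran-2-yl]ethan-1-ol | OCC[C@H]1O[C@]1(C)CC/C=C(\C)[C@H](O[Si](C)(C)C(C)(C)C)CC=C(C)C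
F4 | step 12 | (2R,3R)-3-[(3E,5R)-5-[(tert-butyldimethylsilyl)oxy]-4,8-dimethylnona-3,7-dien-1-yl]-2-(2-iodoethyl)-3-methyloxirane | ICC[C@H]1O[C@]1(C)CC/C=C(\C)[C@H](O[Si](C)(C)C(C)(C)C)CC=C(C)C
F5 | step 12 | {2-[(2R,3R)-3-[(3E,5R)-5-[(tert-butyldimethylsilyl)oxy]-4,8-dimethylnona-3,7-dien-1-yl]-3-methyloxiran-2-yl]ethyl}zinc iodide | I[Zn]CC[C@H]1O[C@]1(C)CC/C=C(\C)[C@H](O[Si](C)(C)C(C)(C)C)CC=C(C)C
F6 | step 1 | (5R)-5-ethenyl-5-methyloxolan-2-ol | OC1CC[C@](C)(C=C)O1
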